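**Plan** (germacrane numbering: ring C1–C10, C14 on C10, C15 on C4, lactone O on C8, C11=C13, C12 carbonyl)

Retrosynthesis cuts, in order: the C6 ester C–O bond and both silyl ethers; the ring bond C5–C6 (alkenyl iodide plus aldehyde); then the lactone O–C12 and C7–C8 bonds together.
The feature that allows the last cut is the α-methylene-γ-butyrolactone ring O–C8–C7–C11(=C13)–C12 with trans substituents at C7 and C8, which is the retron of a γ-substituted 2-alkoxycarbonyl allylboronate adding to a C8 aldehyde.
Forward: a linear C8–C5 aldehyde and a boronate C13–C11(C12)=C7–C6 give the lactone ring first, the ten-membered ring then closes at C5–C6, and acylation and desilylation finish.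
Stereochemistry: C8 from a chiral Brønsted acid (Re face), C7 from the chair transition state and the boronate geometry, C6 from Felkin–Anh addition during ring closure.
Alkene geometry: C1=C10 from syn methylalumination, C4=C5 from syn carbocupration, the side chain from a stabilised Wittig reaction.

Key step: step 11

Assumption: the (R)-configured N-triflylphosphoramide is taken to select the Re face of the C8 aldehyde, as (R)-BINOL phosphoric acids do in allylborations of aliphatic aldehydes; the enantiomeric acid would be used if the sense proved opposite.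

**Route**

Step 1
Reactants: 1 but-3-yn-1-ol
Product: 2 1-[(but-3-yn-1-yloxy)methyl]-4-methoxybenzene
Conditions: NaH, 4-methoxybenzyl chloride, n-Bu4NI (cat.), THF, 0 °C → rt
Reagents that add atoms: 4-methoxybenzyl chloride, COc1ccc(CCl)cc1
Why: Williamson etherification of the primary alkoxide should be clean, and the p-methoxybenzyl ether can later be removed oxidatively beside a silyl ether.

Step 2
Reactants: 2 1-[(but-3-yn-1-yloxy)methyl]-4-methoxybenzene
Product: 4 (E)-6-[(4-methoxybenzyl)oxy]-4-methylhex-3-en-1-ol, via alkenylalane 3 (not isolated)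
Conditions: Me3Al, Cp2ZrCl2 (cat.), CH2Cl2, 0 °C → rt; volatiles removed; n-BuLi, hexane/THF, −78 °C; ethylene oxide, −78 → 0 °C; aqueous sodium potassium tartrate
Reagents that add atoms: trimethylaluminium, C[Al](C)C; ethylene oxide, C1CO1
Why: Zirconium-catalysed methylalumination adds methyl and aluminium syn across the terminal alkyne with aluminium on the terminal carbon, which fixes the E geometry of C1=C10, and the lithium alanate formed with n-BuLi should open ethylene oxide with retention at the alkenyl carbon (alkenylalanate–epoxide alkylation).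

Step 3
Reactants: 4 (E)-6-[(4-methoxybenzyl)oxy]-4-methylhex-3-en-1-ol
Product: 5 1-({[(E)-6-bromo-3-methylhex-3-en-1-yl]oxy}methyl)-4-methoxybenzene
Conditions: CBr4, PPh3, CH2Cl2, 0 °C
Reagents that add atoms: carbon tetrabromide, BrC(Br)(Br)Br
Why: Appel bromination of a primary alcohol runs under neutral conditions that leave the benzylic ether and the trisubstituted alkene untouched.

Step 4
Reactants: 5 1-({[(E)-6-bromo-3-methylhex-3-en-1-yl]oxy}methyl)-4-methoxybenzene; 6 tert-butyldimethyl(prop-2-yn-1-yloxy)silane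
Product: 9 (1E,5E)-2-{[(tert-butyldimethylsilyl)oxy]methyl}-1-iodo-8-[(4-methoxybenzyl)oxy]-6-methylocta-1,5-diene, via Grignard reagent 7 (not isolated), via alkenylcopper 8 (not isolated)
Conditions: Mg, THF, rt; CuBr·SMe2, THF/Me2S, −45 °C; 6, −45 → −20 °C; I2, THF, −60 → 0 °C
Reagents that add atoms: iodine, II
Why: Carbocupration of a terminal alkyne by an alkylcopper–magnesium bromide reagent is a syn addition with the alkyl group on the internal carbon, and iodinolysis with retention then places iodine cis to C3 and trans to C15; the bulky, weakly coordinating silyl ether and THF are chosen to keep copper on the terminal carbon and to avoid β-elimination of the oxygen substituent.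

Step 5
Reactants: 9 (1E,5E)-2-{[(tert-butyldimethylsilyl)oxy]methyl}-1-iodo-8-[(4-methoxybenzyl)oxy]-6-methylocta-1,5-diene
Product: 10 (3E,7E)-7-{[(tert-butyldimethylsilyl)oxy]methyl}-8-iodo-3-methylocta-3,7-dien-1-ol
Conditions: DDQ, CH2Cl2/pH 7 buffer, 0 °C
Reagents that add atoms: none
Why: Oxidative cleavage of the p-methoxybenzyl ether by DDQ should free the C8 alcohol without touching the allylic silyl ether, the alkenyl iodide or the alkenes.

Step 6
Reactants: 10 (3E,7E)-7-{[(tert-butyldimethylsilyl)oxy]methyl}-8-iodo-3-methylocta-3,7-dien-1-ol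
Product: 11 (3E,7E)-7-{[(tert-butyldimethylsilyl)oxy]methyl}-8-iodo-3-methylocta-3,7-dienal
Conditions: Dess–Martin periodinane, NaHCO3, CH2Cl2, 0 °C; used at once
Reagents that add atoms: none
Why: Buffered Dess–Martin oxidation is non-basic and fast, so the β,γ-unsaturated aldehyde should form without migration of C1=C10 into conjugation.

Step 7
Reactants: 12 3,3-diethoxyprop-1-yne
Product: 14 ethyl 4,4-diethoxybut-2-ynoate, via lithium acetylide 13 (not isolated)
Conditions: n-BuLi, THF, −78 °C; ClCO2Et, −78 → 0 °C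
Reagents that add atoms: ethyl chloroformate, CCOC(=O)Cl
Why: Acylation of a lithium acetylide with a chloroformate is a standard route to alkynoates; the ethyl ester matches the acetal so that the ethanol released later cannot scramble the acetal.

Step 8
Reactants: 14 ethyl 4,4-diethoxybut-2-ynoate; 15 2-(iodomethyl)-4,4,5,5-tetramethyl-1,3,2-dioxaborolane
Product: 17 ethyl (Z)-4,4-diethoxy-2-[(4,4,5,5-tetramethyl-1,3,2-dioxaborolan-2-yl)methyl]but-2-enoate, via alkenylalane 16 (not isolated)
Conditions: i-Bu2AlH, HMPA, THF, 0 °C; then 14, 0 °C; then 15, 0 °C → rt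
Reagents that add atoms: none
Why: The i-Bu2AlH–HMPA complex adds hydride to the β-carbon of the alkynoate and aluminium to the α-carbon in a syn sense, and C-alkylation of this α-aluminio acrylate by the iodomethylboronate with retention places C6 trans to the CH2B carbon (conjugate hydroalumination with electrophilic trapping).

Step 9
Reactants: 18 2-[(tert-butyldimethylsilyl)oxy]acetaldehyde; 19 ethyl 2-(triphenyl-λ5-phosphanylidene)propanoate
Product: 20 ethyl (E)-4-[(tert-butyldimethylsilyl)oxy]-2-methylbut-2-enoate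
Conditions: CH2Cl2, rt
Reagents that add atoms: none
Why: Wittig reaction of an α-methyl stabilised ylide with an unhindered aldehyde is strongly E-selective and sets the tiglate-type geometry of the side chain.

Step 10
Reactants: 20 ethyl (E)-4-[(tert-butyldimethylsilyl)oxy]-2-methylbut-2-enoate
Product: 21 (E)-4-[(tert-butyldimethylsilyl)oxy]-2-methylbut-2-enoic acid
Conditions: LiOH, THF/H2O, rt; 1 M HCl to pH 4, 0 °C
Reagents that add atoms: lithium hydroxide, [Li+].[OH-]
Why: Saponification of the ethyl ester should leave the primary silyl ether and the alkene geometry intact.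

Step 11
Reactants: 11 (3E,7E)-7-{[(tert-butyldimethylsilyl)oxy]methyl}-8-iodo-3-methylocta-3,7-dienal; 17 ethyl (Z)-4,4-diethoxy-2-[(4,4,5,5-tetramethyl-1,3,2-dioxaborolan-2-yl)methyl]but-2-enoate
Product: 23 (4R,5S)-4-(diethoxymethyl)-5-[(2E,6E)-6-{[(tert-butyldimethylsilyl)oxy]methyl}-7-iodo-2-methylhepta-2,6-dien-1-yl]-3-methylideneoxolan-2-one, via borate ester 22 (not isolated)
Conditions: (R)-3,3′-bis(2,4,6-triisopropylphenyl)-1,1′-binaphthalene-2,2′-diyl N-(trifluoromethylsulfonyl)phosphoramide (10 mol %), 4 Å molecular sieves, toluene, −20 °C → rt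
Reagents that add atoms: none
Why: The chiral acid hydrogen-bonds to a boronate oxygen and so raises the Lewis acidity of boron, which binds the C8 aldehyde oxygen; the allyl unit is then delivered through a closed six-membered chair with SE2′ transposition, so that C7–C8 and the exocyclic C11=C13 form together to give borate 22. The closest known reaction type is the Brønsted-acid-catalysed allylboration of aldehydes by 2-alkoxycarbonyl allylboronates with in situ lactonisation to α-methylene-γ-butyrolactones, which also runs with chiral BINOL-derived acids. The lactone ring closes in 22 by 5-exo-trig attack of the borate oxygen on the C12 ester carbonyl, with ethoxide passing to boron. C7 is controlled by the boronate geometry: with C6 trans to the CH2B carbon, C6 and the aldehyde chain are both equatorial in the chair, which gives the anti adduct and hence the trans lactone; C8 is controlled by the (R)-configured catalyst, which is expected to expose the Re face of the aldehyde and so to give 8S and, through the chair, 7R. The step needs anti over syn addition, one aldehyde face, and survival of the acetal, the silyl ether and the β,γ-alkene; these rest on the single alkene geometry of 17, on catalyst control (neither partner has a stereocentre), on anhydrous conditions over molecular sieves, and on the aliphatic C8, which cannot ionise to a stabilised cation and so cannot scramble the lactone configuration.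

Step 12
Reactants: 23 (4R,5S)-4-(diethoxymethyl)-5-[(2E,6E)-6-{[(tert-butyldimethylsilyl)oxy]methyl}-7-iodo-2-methylhepta-2,6-dien-1-yl]-3-methylideneoxolan-2-one
Product: 24 (2S,3R)-2-[(2E,6E)-6-{[(tert-butyldimethylsilyl)oxy]methyl}-7-iodo-2-methylhepta-2,6-dien-1-yl]-4-methylidene-5-oxooxolane-3-carbaldehyde
Conditions: TESOTf, 2,6-lutidine, CH2Cl2, 0 °C; then H2O; used at once
Reagents that add atoms: water, O
Why: The silyl triflate ionises the diethyl acetal, 2,6-lutidine traps the oxocarbenium ion as a pyridinium salt and water releases the aldehyde, so the primary silyl ether survives and the enolisable C7 centre meets neither aqueous acid nor strong base (silyl triflate–pyridine acetal cleavage).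

Step 13
Reactants: 24 (2S,3R)-2-[(2E,6E)-6-{[(tert-butyldimethylsilyl)oxy]methyl}-7-iodo-2-methylhepta-2,6-dien-1-yl]-4-methylidene-5-oxooxolane-3-carbaldehyde
Product: 26 (6R,7S,8S)-15-[(tert-butyldimethylsilyl)oxy]-6-hydroxygermacra-1(10),4,11(13)-trien-12,8-olide, via alkenylchromium 25 (not isolated)
Conditions: CrCl2 (excess), NiCl2 (cat.), DMSO, rt, high dilution, slow addition of 24
Reagents that add atoms: none
Why: Intramolecular Nozaki–Hiyama–Kishi reaction: zerovalent nickel formed in situ inserts into the alkenyl iodide, transmetalation to trivalent chromium gives alkenylchromium 25 with retention of the C4=C5 geometry, and its chemoselective addition to the C6 aldehyde closes the ten-membered ring; C6 is expected as 6R from Felkin–Anh approach of C5 anti to the C7–C8 bond with the carbonyl oxygen on the side of C11.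

Step 14
Reactants: 26 (6R,7S,8S)-15-[(tert-butyldimethylsilyl)oxy]-6-hydroxygermacra-1(10),4,11(13)-trien-12,8-olide; 21 (E)-4-[(tert-butyldimethylsilyl)oxy]-2-methylbut-2-enoic acid
Product: 28 (6R,7R,8S)-15-[(tert-butyldimethylsilyl)oxy]-6-({(E)-4-[(tert-butyldimethylsilyl)oxy]-2-methylbut-2-enoyl}oxy)germacra-1(10),4,11(13)-trien-12,8-olide, via mixed anhydride 27 (not isolated)
Conditions: 21, 2,4,6-trichlorobenzoyl chloride, Et3N, toluene, rt; then 26, DMAP, rt
Reagents that add atoms: none
Why: Yamaguchi esterification acylates hindered secondary alcohols with retention at carbon and keeps the stable E geometry of the acid, and prompt acylation also blocks transfer of the lactone from O8 to the free O6.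

Step 15
Reactants: 28 (6R,7R,8S)-15-[(tert-butyldimethylsilyl)oxy]-6-({(E)-4-[(tert-butyldimethylsilyl)oxy]-2-methylbut-2-enoyl}oxy)germacra-1(10),4,11(13)-trien-12,8-olide
Product: 29 (6R,7R,8S)-15-hydroxy-6-{[(E)-4-hydroxy-2-methylbut-2-enoyl]oxy}germacra-1(10),4,11(13)-trien-12,8-olide (CNP0344932.2)
Conditions: HF·pyridine, pyridine, THF, 0 °C → rt
Reagents that add atoms: none
Why: Buffered fluoride desilylation should remove both primary allylic silyl ethers without acyl migration or attack on the α-methylene lactone, and the E side chain cannot lactonise onto its own ester.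

**Compound list**

1 | but-3-yn-1-ol | C#CCCO | starting material
2 | 1-[(but-3-yn-1-yloxy)methyl]-4-methoxybenzene | C#CCCOCc1ccc(OC)cc1 | intermediate
3 | dimethyl{(E)-4-[(4-methoxybenzyl)oxy]-2-methylbut-1-en-1-yl}alane | C[Al](C)/C=C(\C)CCOCc1ccc(OC)cc1 | intermediate
4 | (E)-6-[(4-methoxybenzyl)oxy]-4-methylhex-3-en-1-ol | OCC/C=C(\C)CCOCc1ccc(OC)cc1 | intermediate
5 | 1-({[(E)-6-bromo-3-methylhex-3-en-1-yl]oxy}methyl)-4-methoxybenzene | BrCC/C=C(\C)CCOCc1ccc(OC)cc1 | intermediate
6 | tert-butyldimethyl(prop-2-yn-1-yloxy)silane | C#CCO[Si](C)(C)C(C)(C)C | starting material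
7 | {(E)-6-[(4-methoxybenzyl)oxy]-4-methylhex-3-en-1-yl}magnesium bromide | Br[Mg]CC/C=C(\C)CCOCc1ccc(OC)cc1 | intermediate
8 | {(1E,5E)-2-{[(tert-butyldimethylsilyl)oxy]methyl}-8-[(4-methoxybenzyl)oxy]-6-methylocta-1,5-dien-1-yl}copper | [Cu]/C=C(/CO[Si](C)(C)C(C)(C)C)CC/C=C(\C)CCOCc1ccc(OC)cc1 | intermediate
9 | (1E,5E)-2-{[(tert-butyldimethylsilyl)oxy]methyl}-1-iodo-8-[(4-methoxybenzyl)oxy]-6-methylocta-1,5-diene | COc1ccc(COCC/C(C)=C/CC/C(CO[Si](C)(C)C(C)(C)C)=C\I)cc1 | intermediate
10 | (3E,7E)-7-{[(tert-butyldimethylsilyl)oxy]methyl}-8-iodo-3-methylocta-3,7-dien-1-ol | OCC/C(C)=C/CC/C(CO[Si](C)(C)C(C)(C)C)=C\I | intermediate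
11 | (3E,7E)-7-{[(tert-butyldimethylsilyl)oxy]methyl}-8-iodo-3-methylocta-3,7-dienal | O=CC/C(C)=C/CC/C(CO[Si](C)(C)C(C)(C)C)=C\I | intermediate
12 | 3,3-diethoxyprop-1-yne | C#CC(OCC)OCC | starting material
13 | (3,3-diethoxyprop-1-yn-1-yl)lithium | [Li]C#CC(OCC)OCC | intermediate
14 | ethyl 4,4-diethoxybut-2-ynoate | CCOC(=O)C#CC(OCC)OCC | intermediate
15 | 2-(iodomethyl)-4,4,5,5-tetramethyl-1,3,2-dioxaborolane | CC1(C)OB(CI)OC1(C)C | starting material
16 | ethyl (E)-2-(diisobutylalumanyl)-4,4-diethoxybut-2-enoate | CCOC(OCC)/C=C(/[Al](CC(C)C)CC(C)C)C(=O)OCC | intermediate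
17 | ethyl (Z)-4,4-diethoxy-2-[(4,4,5,5-tetramethyl-1,3,2-dioxaborolan-2-yl)methyl]but-2-enoate | CCOC(OCC)/C=C(/CB1OC(C)(C)C(C)(C)O1)C(=O)OCC | intermediate
18 | 2-[(tert-butyldimethylsilyl)oxy]acetaldehyde | O=CCO[Si](C)(C)C(C)(C)C | starting material
19 | ethyl 2-(triphenyl-λ5-phosphanylidene)propanoate | CCOC(=O)C(C)=P(c1ccccc1)(c1ccccc1)c1ccccc1 | starting material
20 | ethyl (E)-4-[(tert-butyldimethylsilyl)oxy]-2-methylbut-2-enoate | CCOC(=O)/C(C)=C/CO[Si](C)(C)C(C)(C)C | intermediate
21 | (E)-4-[(tert-butyldimethylsilyl)oxy]-2-methylbut-2-enoic acid | OC(=O)/C(C)=C/CO[Si](C)(C)C(C)(C)C | intermediate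
22 | ethyl (3R,4S,6E,10E)-10-{[(tert-butyldimethylsilyl)oxy]methyl}-3-(diethoxymethyl)-11-iodo-6-methyl-2-methylidene-4-[(4,4,5,5-tetramethyl-1,3,2-dioxaborolan-2-yl)oxy]undeca-6,10-dienoate | CCOC(=O)C(=C)[C@@H](C(OCC)OCC)[C@H](C/C(C)=C/CC/C(CO[Si](C)(C)C(C)(C)C)=C\I)OB1OC(C)(C)C(C)(C)O1 | intermediate
23 | (4R,5S)-4-(diethoxymethyl)-5-[(2E,6E)-6-{[(tert-butyldimethylsilyl)oxy]methyl}-7-iodo-2-methylhepta-2,6-dien-1-yl]-3-methylideneoxolan-2-one | C=C1C(=O)O[C@@H](C/C(C)=C/CC/C(CO[Si](C)(C)C(C)(C)C)=C\I)[C@@H]1C(OCC)OCC | intermediate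
24 | (2S,3R)-2-[(2E,6E)-6-{[(tert-butyldimethylsilyl)oxy]methyl}-7-iodo-2-methylhepta-2,6-dien-1-yl]-4-methylidene-5-oxooxolane-3-carbaldehyde | C=C1C(=O)O[C@@H](C/C(C)=C/CC/C(CO[Si](C)(C)C(C)(C)C)=C\I)[C@@H]1C=O | intermediate
25 | alkenylchromium dichloride (trivalent chromium) formed from 24 at C5 | C=C1C(=O)O[C@@H](C/C(C)=C/CC/C(CO[Si](C)(C)C(C)(C)C)=C\[Cr](Cl)Cl)[C@@H]1C=O | intermediate
26 | (6R,7S,8S)-15-[(tert-butyldimethylsilyl)oxy]-6-hydroxygermacra-1(10),4,11(13)-trien-12,8-olide (E C1=C10; C3 and C6 cis on C4=C5; trans lactone) | C=C1C(=O)O[C@H]2C/C(C)=C/CC/C(CO[Si](C)(C)C(C)(C)C)=C\[C@@H](O)[C@H]12 | intermediate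
27 | (E)-4-[(tert-butyldimethylsilyl)oxy]-2-methylbut-2-enoic 2,4,6-trichlorobenzoic anhydride | O=C(OC(=O)c1c(Cl)cc(Cl)cc1Cl)/C(C)=C/CO[Si](C)(C)C(C)(C)C | intermediate
28 | (6R,7R,8S)-15-[(tert-butyldimethylsilyl)oxy]-6-({(E)-4-[(tert-butyldimethylsilyl)oxy]-2-methylbut-2-enoyl}oxy)germacra-1(10),4,11(13)-trien-12,8-olide | C=C1C(=O)O[C@H]2C/C(C)=C/CC/C(CO[Si](C)(C)C(C)(C)C)=C\[C@@H](OC(=O)/C(C)=C/CO[Si](C)(C)C(C)(C)C)[C@H]12 | intermediate
29 | (6R,7R,8S)-15-hydroxy-6-{[(E)-4-hydroxy-2-methylbut-2-enoyl]oxy}germacra-1(10),4,11(13)-trien-12,8-olide | C=C1C(=O)O[C@H]2C/C(C)=C/CC/C(CO)=C\[C@@H](OC(=O)/C(C)=C/CO)[C@H]12 | target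

**Step count and risks**

Total: 15 steps. Longest linear sequence: 11 steps (steps 1–6, then 11–15).

Step 11 (key step). The boronate is deactivated by its ester and by the γ-acetal, so the addition may be slow. Then acid-induced ionisation of the acetal with loss of the boryl group, migration of the β,γ-alkene of the aldehyde into conjugation, or weak discrimination of the aldehyde faces could take over. The fallback makes the same two bonds by a nickel-free chromium-catalysed enantioselective 2-(alkoxycarbonyl)allylation; it sets out from 17 and comes back at 23. Oxidation of the C–B bond of 17 (NaBO3·4H2O, THF/H2O) should give ethyl (Z)-4,4-diethoxy-2-(hydroxymethyl)but-2-enoate F1, and Appel bromination (CBr4, PPh3, CH2Cl2) ethyl (E)-2-(bromomethyl)-4,4-diethoxybut-2-enoate F2. F2 would then add to aldehyde 11 under CrCl2 (cat.), 1,8-bis(4-isopropyl-4,5-dihydrooxazol-2-yl)-3,6-diphenyl-9H-carbazole, Mn and Cp2ZrCl2 in THF, the ligand enantiomer being chosen for the Re face. The allylchromium species adds through a chair to give the anti adduct, ethyl (3R,4S,6E,10E)-10-{[(tert-butyldimethylsilyl)oxy]methyl}-3-(diethoxymethyl)-4-hydroxy-11-iodo-6-methyl-2-methylideneundeca-6,10-dienoate F3, and the alkenyl iodide stays inert without nickel. Warming F3 with pyridinium p-toluenesulfonate in toluene closes the lactone to 23.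

Step 13. The ring closure may add to the wrong face of the C6 aldehyde, couple between molecules, or let the exocyclic alkene of 24 drift into conjugation or the lactone transfer to the new C6 alkoxide during the slow addition. The fallback answers the facial problem; it sets out from 24 and comes back at 28. If the closure gives mainly the epimeric alcohol, (6S,7S,8S)-15-[(tert-butyldimethylsilyl)oxy]-6-hydroxygermacra-1(10),4,11(13)-trien-12,8-olide F4, this is esterified with acid 21 under Mitsunobu conditions (PPh3, diisopropyl azodicarboxylate, toluene, 0 °C). The inversion at C6 gives 28 directly, so either facial outcome of the ring closure can be used.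

Step 4. The organocopper reagent may add in the reverse orientation, with copper on the internal carbon followed by β-elimination of the silyloxy group to an allene, or it may simply deprotonate the alkyne. The fallback forms the C3–C4 bond by cross-coupling on a template of fixed geometry; it sets out from 5 and comes back at 9. Commercial 3-(trimethylsilyl)prop-2-yn-1-ol undergoes hydroxyl-directed trans-hydrostannation (Bu3SnH, [Cp*RuCl]4 cat., CH2Cl2) to (Z)-2-(tributylstannyl)-3-(trimethylsilyl)prop-2-en-1-ol F5. Iododestannylation (I2, CH2Cl2, 0 °C) gives (Z)-2-iodo-3-(trimethylsilyl)prop-2-en-1-ol F6, and silylation (TBSCl, imidazole, DMF) tert-butyl{[(Z)-2-iodo-3-(trimethylsilyl)prop-2-en-1-yl]oxy}dimethylsilane F7. Bromide 5 is converted with Zn and LiCl in THF into {(E)-6-[(4-methoxybenzyl)oxy]-4-methylhex-3-en-1-yl}zinc bromide F8. Negishi coupling of F8 with F7 (Pd(dppf)Cl2, THF/NMP) gives, with retention, (1E,5E)-2-{[(tert-butyldimethylsilyl)oxy]methyl}-8-[(4-methoxybenzyl)oxy]-6-methyl-1-(trimethylsilyl)octa-1,5-diene F9. Iododesilylation with retention (N-iodosuccinimide, MeCN/ClCH2CN, 0 °C) returns 9.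

**Further compounds**

F1 | step 11 | ethyl (Z)-4,4-diethoxy-2-(hydroxymethyl)but-2-enoate | CCOC(OCC)/C=C(/CO)C(=O)OCC
F2 | step 11 | ethyl (E)-2-(bromomethyl)-4,4-diethoxybut-2-enoate | CCOC(OCC)/C=C(/CBr)C(=O)OCC
F3 | step 11 | ethyl (3R,4S,6E,10E)-10-{[(tert-butyldimethylsilyl)oxy]methyl}-3-(diethoxymethyl)-4-hydroxy-11-iodo-6-methyl-2-methylideneundeca-6,10-dienoate | CCOC(=O)C(=C)[C@@H](C(OCC)OCC)[C@H](C/C(C)=C/CC/C(CO[Si](C)(C)C(C)(C)C)=C\I)O
F4 | step 13 | (6S,7S,8S)-15-[(tert-butyldimethylsilyl)oxy]-6-hydroxygermacra-1(10),4,11(13)-trien-12,8-olide | C=C1C(=O)O[C@H]2C/C(C)=C/CC/C(CO[Si](C)(C)C(C)(C)C)=C\[C@H](O)[C@H]12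
F5 | step 4 | (Z)-2-(tributylstannyl)-3-(trimethylsilyl)prop-2-en-1-ol | OC/C([Sn](CCCC)(CCCC)CCCC)=C/[Si](C)(C)C
F6 | step 4 | (Z)-2-iodo-3-(trimethylsilyl)prop-2-en-1-ol | OC/C(I)=C/[Si](C)(C)C
F7 | step 4 | tert-butyl{[(Z)-2-iodo-3-(trimethylsilyl)prop-2-en-1-yl]oxy}dimethylsilane | CC(C)(C)[Si](C)(C)OC/C(I)=C/[Si](C)(C)C
F8 | step 4 | {(E)-6-[(4-methoxybenzyl)oxy]-4-methylhex-3-en-1-yl}zinc bromide | Br[Zn]CC/C=C(\C)CCOCc1ccc(OC)cc1
F9 | step 4 | (1E,5E)-2-{[(tert-butyldimethylsilyl)oxy]methyl}-8-[(4-methoxybenzyl)oxy]-6-methyl-1-(trimethylsilyl)octa-1,5-diene | COc1ccc(COCC/C(C)=C/CC/C(CO[Si](C)(C)C(C)(C)C)=C\[Si](C)(C)C)cc1
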